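If a flask is judged by its product, I ask what becomes of open intermediate, which either couples with second intermediate or is lost to capture agent and to decomposition.

    substrate ⇌ open intermediate (K1 = 25, k1 = 0.079 min⁻¹, Ea1 = 87.0 kJ mol⁻¹, ΔH1 = −25.0 kJ mol⁻¹)
    partner → second intermediate (k2 = 0.17 min⁻¹, Ea2 = 76.0 kJ mol⁻¹)
    open intermediate + second intermediate → product (k3 = 13 L mol⁻¹ min⁻¹, Ea3 = 57.0 kJ mol⁻¹)
    open intermediate + capture agent → trapped intermediate (k4 = 1.3 L mol⁻¹ min⁻¹, Ea4 = 60.0 kJ mol⁻¹)
    partner + product ⇌ idle adduct, settled at all times (K5 = 200 L mol⁻¹, ΔH5 = 2.00 kJ mol⁻¹)
    open intermediate → decomposed reagent (k6 = 0.022 min⁻¹, Ea6 = 94.0 kJ mol⁻¹)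
    (constants at 5 °C)

the same everywhere: substrate 0.014 M; partner 1.10 equiv; capture agent 4.20 mM; time 25 min
- Monday's: temperature 5 °C
- Thursday's: temperature 45 °C
- Saturday's: temperature 25 °C

- for product the idle adduct is counted in
- at 5 °C the constants are as listed, elsewhere as the activation energies and enthalpies make them

1. which flask leads in amount of product, in percent of the substrate charged ("all alike" within 1.5 percentage points) (Monday's / Thursday's / Saturday's / all alike)
2. how much product is there at the end, in percent of the substrate charged: Monday's
3. how much product is there at the end, in percent of the substrate charged: Thursday's
4. how much product is there at the end, in percent of the substrate charged: Saturday's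

In Saturday's flask, the break-even level, the concentration of second intermediate at which open intermediate couples exactly as fast as it is lost (decomposition constant plus capture constant times [capture agent], over the coupling constant), is 5.41 mM. At any moment the coupling share, a selectivity, is [second intermediate] over [second intermediate] plus that level. Each coupling spends one second intermediate, so with [capture agent] held at its charge the ratio of rates integrates in closed form: the amount lost is the level times the logarithm of starting over final [second intermediate].

Suppose partner were converted at once, giving 15.4 mM from the start. That overstates the flask, so I take what it gives as a ceiling. Replacing the logarithmic mean by the larger plain mean keeps it a ceiling and leaves a quadratic, which gives 66.5% for Saturday's. Thursday's level is higher, 13.1 mM, and its ceiling is 47.8%.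

For a floor I hold the level throughout at what the ceiling leaves: 53.0% for Saturday's, 39.8% for Thursday's. This is a hand floor, not a proof; it leans on partner's step being quicker than substrate's opening, as it is below 58.4 °C. I commit to the middles, 59.7% for Saturday's and 43.8% for Thursday's.

Monday's flask has a low level, 2.11 mM, and a ceiling of 82.1%, but the forward step of its opening, taken alone, has a time constant of 12.7 min against 25 min. So I treat it as two pseudo-first-order steps in series, guessing [second intermediate] at half its possible amount. In this reckoning open intermediate leaves at 0.128 min⁻¹, 70.3% of the substrate has passed through, and my estimate of the yield is 55.1%. My leader is Saturday's.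

The forecast names Saturday's, with 56% for Monday's, 46% for Thursday's and 62% for Saturday's, on the ground that there “coupling beats decomposition by the best margin”. Its Saturday's figure stands inside my bracket and above my middle.

The simulation gives 55.2% for Monday's, 42.3% for Thursday's and 61.0% for Saturday's, so Saturday's leads.

Saturday's result lies inside the bracket. The forecast's order turns with a later reading: after 250 min Monday's flask stands at 77.4%, above Saturday's 61.0%. That Monday's figure lies below Monday's ceiling. Saturday's flask run at 10 °C has a level of 2.67 mM, a ceiling of 78.7% and a floor of 62.1%. That flask ends at 68.0%, with 5.85% still open intermediate.

The constants are those of an exercise; the run is a simulation.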